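**Retrosynthetic overview**

1. Guttiferone B ⇐ C3 aroylation and C5 bridgehead geranylation of the methyl enol ether of 7-geranyl-8,8-dimethyl-1-prenylbicyclo[3.3.1]nonane-2,4,9-trione.
2. Ring A of that trione (C1–C2–C3–C4–C5–C9) ⇐ one-carbon ring expansion of the five-membered ring C1–C2–C4–C5–C9 of a bicyclo[3.2.1]octane: a carbenoid CH2 (the future C3) is added across the enediol C2=C4, then the C2–C4 bond is cut oxidatively.
3. The feature that makes this possible is the C2–C4 bond flanked by two oxygen-bearing carbons (acyloin level) in the strained cyclopentene ring of the bicyclo[3.2.1] system; only this bond, once spanned by the cyclopropane, gives two carbonyls on scission.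
4. Bicyclo[3.2.1] dione ⇐ desymmetrising intramolecular alkylation (ring B closed at C5–C6) of a 2,2-disubstituted cyclopentane-1,3-dione whose only stereocentre, C7, selects between the two diastereotopic α-methylenes and so fixes C1.
5. That dione ⇐ Claisen rearrangement (C1–C8 bond) and organocatalytic enal reduction (C7). Ring order: cyclopentanedione ring, then ring B, then ring A by expansion.

Key step: step 14

Remark on numbering: all intermediates carry the atom numbers of the final bicyclo[3.3.1]nonane core (C1 prenyl bridgehead, C2/C4 carbonyl carbons, C3, C5 geranyl bridgehead, C6 CH2, C7 CH-geranyl, C8 CMe2, C9 bridging carbonyl).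
Assumption 1: in step 8 the catalyst enantiomer is chosen by analogy with the reported reduction of β-methylcinnamaldehyde (large β-group in the place of phenyl); if the other aldehyde enantiomer forms, the catalyst antipode is used.
Assumption 2: O-methylation in step 15 is drawn at the less hindered O4; the 2-methoxy regioisomer would follow the same steps and converge in step 20.
Assumption 3: the oxidative ring enlargement of step 14 is taken as a known reaction type for acyloin-derived bis(silyloxy)cyclopropanes; this rests on recollection of the literature and was not checked here.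

**Route**

Step 1
Reactants: 1 cyclopentane-1,3-dione; 2 prenyl bromide
Product: 3 2-prenylcyclopentane-1,3-dione
Conditions: KOH, H2O, rt → 60 °C
Reagents that add atoms: none
Why: C-allylation of the vinylogous acid in water, where the hydrogen-bonded enolate oxygens favour attack through carbon, should give the 2-monoalkyl dione; no stereocentre.

Step 2
Reactants: 3 2-prenylcyclopentane-1,3-dione
Product: 4 3-chloro-2-prenylcyclopent-2-en-1-one
Conditions: (COCl)2, DMF (cat.), CH2Cl2, 0 °C
Reagents that add atoms: oxalyl chloride, ClC(=O)C(=O)Cl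
Why: Vilsmeier-type activation converts the vinylogous acid into the vinylogous acid chloride, the electrophile for enol ether formation.

Step 3
Reactants: 5 1,1-dibromo-2-methylprop-1-ene; 6 geranyl bromide
Product: 7 (5E)-3-bromo-2,6,10-trimethylundeca-2,5,9-triene
Conditions: n-BuLi, THF/Et2O/pentane, −110 °C; then 6, −110 → −78 °C
Reagents that add atoms: none
Why: Bromine–lithium exchange gives the α-bromoalkenyllithium, which should be alkylated by the allylic bromide in SN2 fashion with the E-geranyl unit intact; the gem-dimethyl terminus removes any alkene-geometry issue.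

Step 4
Reactants: 7 vinyl bromide; 8 2,2-dimethoxyacetaldehyde (anhydrous)
Product: 9 (5E)-1,1-dimethoxy-6,10-dimethyl-3-(propan-2-ylidene)undeca-5,9-dien-2-ol (racemic)
Conditions: t-BuLi (2 equiv), Et2O, −78 °C; then 8, −78 °C
Reagents that add atoms: none
Why: Halogen–lithium exchange and 1,2-addition of the alkenyllithium to the aldehyde; the carbinol centre is racemic and is erased in step 6.

Step 5
Reactants: 9 allylic alcohol; 4 chloro-enone
Product: 10 3-alkoxy-2-prenylcyclopent-2-en-1-one (allyl vinyl ether)
Conditions: NaH, THF, 0 °C → rt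
Reagents that add atoms: none
Why: Addition–elimination of the alkoxide at the β-carbon of the β-chloro enone should give the vinylogous ester, which is the allyl vinyl ether needed for the Claisen step.

Step 6
Reactants: 10 allyl vinyl ether
Product: 11 2-prenyl-2-[(3E,5E)-3-(2,2-dimethoxyethylidene)-2,6,10-trimethylundeca-5,9-dien-2-yl]cyclopentane-1,3-dione
Conditions: toluene, 110 °C, sealed tube
Reagents that add atoms: none
Why: Claisen [3,3] rearrangement forms the C1–C8 bond between two fully substituted carbons and returns the symmetric 1,3-dione, so C1 is not yet stereogenic; the geometry of the new C6=C7 alkene is irrelevant because step 8 is stereoconvergent.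

Step 7
Reactants: 11 unsaturated acetal
Product: 12 enal (C5 aldehyde, C6=C7, geranyl on C7)
Conditions: PPTS, acetone/H2O, rt
Reagents that add atoms: water, O
Why: Mild acid hydrolysis of an α,β-unsaturated acetal is fast and should leave the prenyl-type alkenes and the dione alone.

Step 8
Reactants: 12 enal
Product: 13 (3S)-3-geranyl-4-methyl-4-(1-prenyl-2,5-dioxocyclopentyl)pentanal
Conditions: (R)-2-tert-butyl-3-methylimidazolidin-4-one·CCl3CO2H (20 mol %), diethyl 2,6-dimethyl-1,4-dihydropyridine-3,5-dicarboxylate (1.2 equiv), CHCl3, −30 °C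
Reagents that add atoms: none
Why: Iminium-catalysed transfer hydrogenation of a β,β-disubstituted enal should set C7 by hydride delivery anti to the catalyst tert-butyl group, with the E and Z enals converging through iminium/dienamine equilibration; ketones and isolated alkenes are not touched.

Step 9
Reactants: 13 aldehyde
Product: 14 (3S)-3-geranyl-4-methyl-4-(1-prenyl-2,5-dioxocyclopentyl)pentanoic acid
Conditions: NaClO2, NaH2PO4, 2-methylbut-2-ene, t-BuOH/H2O, 0 °C → rt
Reagents that add atoms: sodium chlorite, [Na+].[O-]Cl=O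
Why: Pinnick oxidation is selective for the aldehyde, and the scavenger protects the trisubstituted alkenes from hypochlorite.

Step 10
Reactants: 14 acid
Product: 16 2-[(3R,5E)-3-(iodomethyl)-2,6,10-trimethylundeca-5,9-dien-2-yl]-2-prenylcyclopentane-1,3-dione, via Barton ester 15 (not isolated)
Conditions: 1-hydroxypyridine-2(1H)-thione, DCC, DMAP (cat.), CH2Cl2, 0 °C, dark; then CHI3, hν (tungsten lamp), rt
Reagents that add atoms: iodoform, IC(I)I; 1-hydroxypyridine-2(1H)-thione, On1ccccc1=S (carried only in 15)
Why: Barton decarboxylative iodination removes the former aldehyde carbon, which has served its purpose as the activating group for step 8, and leaves C6 as a primary iodide; C7 is untouched (the descriptor changes to R only because CH2I outranks the quaternary carbon).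

Step 11
Reactants: 16 iodide
Product: 17 3-geranyl-4,4-dimethyl-5-prenylbicyclo[3.2.1]octane-6,8-dione (C2 and C9 carbonyls, C4 methylene, C5–H)
Conditions: KN(SiMe3)2 (1.1 equiv), THF (high dilution), −78 → 0 °C
Reagents that add atoms: none
Why: Intramolecular ketone enolate alkylation (6-(enolendo)-exo-tet) closes ring B at C5–C6 through a chair in which the C1–C2 and C5–C4 bonds are necessarily axial and the C7 geranyl group sits equatorial, which only one of the two diastereotopic α-methylenes allows; this sets C1 and C5 relative to C7 with the geranyl group exo.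

Step 12
Reactants: 17 bicyclic dione
Product: 18 7-hydroxy derivative of 17 (acyloin, OH on C4)
Conditions: KN(SiMe3)2, THF, −78 °C; then 2-(phenylsulfonyl)-3-phenyloxaziridine, −78 °C
Reagents that add atoms: 2-(phenylsulfonyl)-3-phenyloxaziridine, O=S(=O)(c1ccccc1)N1OC1c1ccccc1
Why: C4 is the only enolisable position (C1 is quaternary, C5 is a bridgehead), so Davis hydroxylation should be regiospecific; the new centre is erased in step 13.

Step 13
Reactants: 18 acyloin
Product: 19 6,7-bis(trimethylsilyloxy)bicyclo[3.2.1]oct-6-en-8-one derivative (C2=C4 enediol bis-silyl ether)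
Conditions: Me3SiOTf (2.5 equiv), Et3N, CH2Cl2, 0 °C
Reagents that add atoms: trimethylsilyl trifluoromethanesulfonate, C[Si](C)(C)OS(=O)(=O)C(F)(F)F
Why: O-silylation and silyl enol ether formation towards the only available α-carbon give the acyloin-type 1,2-bis(silyloxy)alkene.

Step 14
Reactants: 19 enediol bis-silyl ether
Product: 21 7-geranyl-8,8-dimethyl-1-prenylbicyclo[3.3.1]nonane-2,4,9-trione, via bis(silyloxy)cyclopropane 20 (not isolated)
Conditions: Et2Zn, CH2I2, CH2Cl2, −20 → 0 °C; filter, concentrate; then FeCl3 (2.2 equiv), DMF, 0 °C; dilute HCl work-up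
Reagents that add atoms: diiodomethane, ICI
Why: The zinc carbenoid adds CH2 (the future C3) to the most electron-rich and strained alkene, the enediol bis-silyl ether C2=C4, and FeCl3 then oxidises the 1,2-bis(silyloxy)cyclopropane by single-electron transfer so that the internal C2–C4 bond breaks and both carbons end as carbonyls with C3 between them. The closest known reaction type is the Ito–Saegusa oxidative ring enlargement of silyloxycyclopropanes, here in its acyloin version (1,2-bis(silyloxy)bicyclo[n.1.0]alkane to cycloalkane-1,3-dione), after a Furukawa–Simmons–Smith cyclopropanation of a silyl enol ether. The cyclopropane is closed by [2+1] addition, and ring A arises when the zero-atom bridge of the bicyclo[3.1.0]hexane unit is cut; no ring is closed by a new ring bond in the expansion itself and ring B is untouched. No stereocentre is formed or broken: C1, C5 and C7 carry through because no bond to them changes, and the transient centres C2 and C4 become trigonal. The step needs scission of C2–C4 and not of C2–C3 or C3–C4, which the substrate secures because only the internal bond joins two oxygen-bearing carbons, and it needs chemoselectivity over five trisubstituted alkenes, which the far more electron-rich bis(silyloxy) alkene and cyclopropane should provide.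

Step 15
Reactants: 21 trione
Product: 22 7-geranyl-4-methoxy-8,8-dimethyl-1-prenylbicyclo[3.3.1]non-3-ene-2,9-dione
Conditions: Me3SiCHN2, MeOH/toluene, 0 °C → rt
Reagents that add atoms: (trimethylsilyl)diazomethane, C[Si](C)(C)C=[N+]=[N-]
Why: O-methylation of the vinylogous acid under non-basic conditions avoids retro-Claisen cleavage and should occur at the less hindered oxygen, remote from C1 and the gem-dimethyl group.

Step 16
Reactants: 22 methyl enol ether; 6 geranyl bromide
Product: 23 5,7-digeranyl-4-methoxy-8,8-dimethyl-1-prenylbicyclo[3.3.1]non-3-ene-2,9-dione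
Conditions: LiN(i-Pr)2, THF, −78 °C; then 6, −78 → 0 °C
Reagents that add atoms: none
Why: Bridgehead lithiation at C5 (α to the C9 ketone) and alkylation is precedented for enol ethers of bicyclo[3.3.1]nonane-2,4,9-triones; the bridgehead geometry forces retention, so C5 is set by the ring system.

Step 17
Reactants: 24 3,4-dihydroxybenzoic acid
Product: 25 tert-butyldimethylsilyl 3,4-bis(tert-butyldimethylsilyloxy)benzoate
Conditions: t-BuMe2SiCl (3.3 equiv), imidazole, DMF, rt
Reagents that add atoms: tert-butyldimethylsilyl chloride, CC(C)(C)[Si](C)(C)Cl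
Why: Exhaustive silylation protects both phenols and gives the silyl ester needed for neutral acid chloride formation.

Step 18
Reactants: 25 tris-silyl compound
Product: 26 3,4-bis(tert-butyldimethylsilyloxy)benzoyl chloride
Conditions: (COCl)2, DMF (cat.), CH2Cl2, 0 °C → rt
Reagents that add atoms: oxalyl chloride, ClC(=O)C(=O)Cl
Why: Silyl esters are converted directly into acid chlorides by oxalyl chloride/DMF without acid that would cleave the aryl silyl ethers.

Step 19
Reactants: 23 bridgehead-geranylated enol ether; 26 acid chloride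
Product: 27 3-[3,4-bis(tert-butyldimethylsilyloxy)benzoyl] derivative of 23
Conditions: lithium 2,2,6,6-tetramethylpiperidide, THF, −78 °C; then 26, −78 °C
Reagents that add atoms: none
Why: With both bridgeheads now quaternary, the hindered amide base lithiates the vinylic C3–H of the vinylogous ester and the vinyllithium is acylated, as precedented for C3 benzoylation of this ring system.

Step 20
Reactants: 27 protected guttiferone B
Product: 28 guttiferone B
Conditions: LiOH, 1,4-dioxane/H2O, 90 °C (degassed); then 1 M HCl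
Reagents that add atoms: lithium hydroxide, [Li+].[OH-]
Why: Hydroxide addition–elimination at C4 cleaves the vinylogous methyl ester and the same medium cleaves the two aryl silyl ethers, without the acid that would cyclise the prenyl groups onto the enol.

**Compound list**

1 | cyclopentane-1,3-dione | O=C1CCC(=O)C1 | starting material
2 | 1-bromo-3-methylbut-2-ene (prenyl bromide) | CC(C)=CCBr | starting material
3 | 2-(3-methylbut-2-en-1-yl)cyclopentane-1,3-dione | O=C1CCC(=O)C1CC=C(C)C | intermediate
4 | 3-chloro-2-(3-methylbut-2-en-1-yl)cyclopent-2-en-1-one | O=C1CCC(Cl)=C1CC=C(C)C | intermediate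
5 | 1,1-dibromo-2-methylprop-1-ene | CC(C)=C(Br)Br | starting material
6 | (2E)-1-bromo-3,7-dimethylocta-2,6-diene (geranyl bromide) | CC(C)=CCC/C(C)=C/CBr | starting material
7 | (5E)-3-bromo-2,6,10-trimethylundeca-2,5,9-triene | CC(C)=C(Br)C/C=C(\C)CCC=C(C)C | intermediate
8 | 2,2-dimethoxyacetaldehyde | O=CC(OC)OC | starting material
9 | (5E)-1,1-dimethoxy-6,10-dimethyl-3-(propan-2-ylidene)undeca-5,9-dien-2-ol, racemic | CC(C)=C(C/C=C(\C)CCC=C(C)C)C(O)C(OC)OC | intermediate
10 | 3-{[(5E)-1,1-dimethoxy-6,10-dimethyl-3-(propan-2-ylidene)undeca-5,9-dien-2-yl]oxy}-2-(3-methylbut-2-en-1-yl)cyclopent-2-en-1-one, racemic | O=C1CCC(OC(C(OC)OC)C(C/C=C(\C)CCC=C(C)C)=C(C)C)=C1CC=C(C)C | intermediate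
11 | 2-[(3E,5E)-3-(2,2-dimethoxyethylidene)-2,6,10-trimethylundeca-5,9-dien-2-yl]-2-(3-methylbut-2-en-1-yl)cyclopentane-1,3-dione (achiral; the 3Z isomer may accompany it) | O=C1CCC(=O)C1(CC=C(C)C)C(C)(C)/C(C/C=C(\C)CCC=C(C)C)=C/C(OC)OC | intermediate
12 | (2E)-3-[(2E)-3,7-dimethylocta-2,6-dien-1-yl]-4-methyl-4-[1-(3-methylbut-2-en-1-yl)-2,5-dioxocyclopentyl]pent-2-enal | O=C1CCC(=O)C1(CC=C(C)C)C(C)(C)/C(C/C=C(\C)CCC=C(C)C)=C/C=O | intermediate
13 | (3S)-3-[(2E)-3,7-dimethylocta-2,6-dien-1-yl]-4-methyl-4-[1-(3-methylbut-2-en-1-yl)-2,5-dioxocyclopentyl]pentanal | CC(C)=CCC/C(C)=C/C[C@@H](CC=O)C(C)(C)C1(CC=C(C)C)C(=O)CCC1=O | intermediate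
14 | (3S)-3-[(2E)-3,7-dimethylocta-2,6-dien-1-yl]-4-methyl-4-[1-(3-methylbut-2-en-1-yl)-2,5-dioxocyclopentyl]pentanoic acid | CC(C)=CCC/C(C)=C/C[C@@H](CC(=O)O)C(C)(C)C1(CC=C(C)C)C(=O)CCC1=O | intermediate
15 | 2-thioxopyridin-1(2H)-yl ester of 14 (Barton ester, not isolated) | CC(C)=CCC/C(C)=C/C[C@@H](CC(=O)On1ccccc1=S)C(C)(C)C1(CC=C(C)C)C(=O)CCC1=O | intermediate
16 | 2-[(3R,5E)-3-(iodomethyl)-2,6,10-trimethylundeca-5,9-dien-2-yl]-2-(3-methylbut-2-en-1-yl)cyclopentane-1,3-dione | CC(C)=CCC/C(C)=C/C[C@@H](CI)C(C)(C)C1(CC=C(C)C)C(=O)CCC1=O | intermediate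
17 | 3-geranyl-4,4-dimethyl-5-prenylbicyclo[3.2.1]octane-6,8-dione; geranyl exo (equatorial on the six-membered ring, anti to the C(=O)–CH2 bridge), C1, C5 and C7 configured as in 28 | CC(C)=CCC/C(C)=C/C[C@H]1C[C@H]2C(=O)[C@](CC=C(C)C)(C(=O)C2)C1(C)C | intermediate
18 | 7-hydroxy derivative of 17 (hydroxyl on C4; carbinol configuration not defined, erased in step 13) | CC(C)=CCC/C(C)=C/C[C@H]1C[C@H]2C(=O)[C@](CC=C(C)C)(C(=O)C2O)C1(C)C | intermediate
19 | 3-geranyl-4,4-dimethyl-5-prenyl-6,7-bis(trimethylsilyloxy)bicyclo[3.2.1]oct-6-en-8-one | CC(C)=CCC/C(C)=C/C[C@H]1C[C@H]2C(=O)[C@](CC=C(C)C)(C(O[Si](C)(C)C)=C2O[Si](C)(C)C)C1(C)C | intermediate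
20 | 7-geranyl-8,8-dimethyl-1-prenyl-2,4-bis(trimethylsilyloxy)tricyclo[3.3.1.0(2,4)]nonan-9-one (core numbering; cyclopropane expected on the face syn to C9, its two centres transient; not isolated) | CC(C)=CCC/C(C)=C/C[C@H]1C[C@H]2C(=O)[C@](CC=C(C)C)(C3(O[Si](C)(C)C)CC23O[Si](C)(C)C)C1(C)C | intermediate
21 | 7-geranyl-8,8-dimethyl-1-prenylbicyclo[3.3.1]nonane-2,4,9-trione (drawn as triketone; C1, C5, C7 as in 28, C5–H) | CC(C)=CCC/C(C)=C/C[C@H]1C[C@H]2C(=O)[C@](CC=C(C)C)(C(=O)CC2=O)C1(C)C | intermediate
22 | 7-geranyl-4-methoxy-8,8-dimethyl-1-prenylbicyclo[3.3.1]non-3-ene-2,9-dione | CC(C)=CCC/C(C)=C/C[C@H]1C[C@H]2C(=O)[C@](CC=C(C)C)(C(=O)C=C2OC)C1(C)C | intermediate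
23 | 5,7-digeranyl-4-methoxy-8,8-dimethyl-1-prenylbicyclo[3.3.1]non-3-ene-2,9-dione | CC(C)=CCC/C(C)=C/C[C@H]1C[C@@]2(C/C=C(\C)CCC=C(C)C)C(=O)[C@](CC=C(C)C)(C(=O)C=C2OC)C1(C)C | intermediate
24 | 3,4-dihydroxybenzoic acid | O=C(O)c1ccc(O)c(O)c1 | starting material
25 | tert-butyldimethylsilyl 3,4-bis(tert-butyldimethylsilyloxy)benzoate | CC(C)(C)[Si](C)(C)OC(=O)c1ccc(O[Si](C)(C)C(C)(C)C)c(O[Si](C)(C)C(C)(C)C)c1 | intermediate
26 | 3,4-bis(tert-butyldimethylsilyloxy)benzoyl chloride | O=C(Cl)c1ccc(O[Si](C)(C)C(C)(C)C)c(O[Si](C)(C)C(C)(C)C)c1 | intermediate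
27 | 3-[3,4-bis(tert-butyldimethylsilyloxy)benzoyl]-5,7-digeranyl-4-methoxy-8,8-dimethyl-1-prenylbicyclo[3.3.1]non-3-ene-2,9-dione | CC(C)=CCC/C(C)=C/C[C@H]1C[C@@]2(C/C=C(\C)CCC=C(C)C)C(=O)[C@](CC=C(C)C)(C(=O)C(C(=O)c3ccc(O[Si](C)(C)C(C)(C)C)c(O[Si](C)(C)C(C)(C)C)c3)=C2OC)C1(C)C | intermediate
28 | guttiferone B, (1R,5R,7S) for the tautomer drawn | CC(C)=CCC/C(C)=C/C[C@H]1C[C@@]2(C/C=C(\C)CCC=C(C)C)C(=O)[C@](CC=C(C)C)(C(=O)C(C(=O)c3ccc(O)c(O)c3)=C2O)C1(C)C | target

**Step count and risks**

Total step count: 20. Longest linear sequence: 16 steps (1, 2, 5–16, 19, 20, from cyclopentane-1,3-dione).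

Steps most likely to fail:

Step 14 (key step). The carbenoid may also cyclopropanate side-chain alkenes, and the iron oxidation may open the cyclopropane at an external bond (giving a methylated acyloin) or trigger cationic cyclisation of the polyene. The fallback moves the one-carbon ring expansion to the ketone stage; it sets out from 17 and comes back at 21. Me3SiCHN2 with Sc(OTf)3 should insert CH2 between C2 and the less substituted C4 of the less hindered ketone to give bicyclo[3.3.1]nonane-2,9-dione F1. One-pot dehydrogenation (LiN(i-Pr)2, then N-tert-butylbenzenesulfinimidoyl chloride) gives enone F2, nucleophilic epoxidation (t-BuOOH, DBU) gives epoxy ketone F3, and Pd(PPh3)4/dppe isomerisation of the α,β-epoxy ketone gives the β-diketone 21.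

Step 6. The hindered allyl enol ether may eliminate thermally (retro-ene loss of the diene) or ionise and recombine to the linear C-allyl isomer instead of undergoing the [3,3] shift that must join two fully substituted carbons. The fallback builds the C1–C8 bond before C1 carries the prenyl group; it sets out from 1 and 9 and comes back at 11. Oxalyl chloride converts 1 into 3-chlorocyclopent-2-en-1-one F4, NaH and 9 give enol ether F5, the Claisen rearrangement onto an unsubstituted position gives the enolisable 2-monosubstituted dione F6, and Pd(PPh3)4-catalysed Tsuji–Trost C-allylation with methyl 3-methylbut-2-enyl carbonate installs the prenyl group.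

Step 8. Iminium formation and hydride transfer may be slow at a β-carbon bearing a tert-alkyl group, so that amine-catalysed intramolecular aldol addition of the product aldehyde to a ring ketone or loss of enantiopurity competes. The fallback replaces organocatalysis by allylic-alcohol hydrogenation; it sets out from 12 and comes back at 14. NaBH(OAc)3 should reduce only the aldehyde to allylic alcohol F7 (E isomer purified), Ru(OAc)2(BINAP)/H2, with the BINAP antipode chosen by the allylic-alcohol facial rule, should hydrogenate only that alkene to saturated alcohol F8, and TEMPO/NaOCl/NaClO2 oxidation gives acid 14 directly.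

**Further compounds**

F1 | step 14 | 7-geranyl-8,8-dimethyl-1-prenylbicyclo[3.3.1]nonane-2,9-dione | CC(C)=CCC/C(C)=C/C[C@H]1C[C@H]2C(=O)[C@](CC=C(C)C)(C(=O)CC2)C1(C)C
F2 | step 14 | 7-geranyl-8,8-dimethyl-1-prenylbicyclo[3.3.1]non-3-ene-2,9-dione | CC(C)=CCC/C(C)=C/C[C@H]1C[C@H]2C(=O)[C@](CC=C(C)C)(C(=O)C=C2)C1(C)C
F3 | step 14 | 3,4-epoxy-7-geranyl-8,8-dimethyl-1-prenylbicyclo[3.3.1]nonane-2,9-dione | CC(C)=CCC/C(C)=C/C[C@H]1C[C@H]2C(=O)[C@](CC=C(C)C)(C(=O)C3OC23)C1(C)C
F4 | step 6 | 3-chlorocyclopent-2-en-1-one | O=C1CCC(Cl)=C1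
F5 | step 6 | 3-{[(5E)-1,1-dimethoxy-6,10-dimethyl-3-(propan-2-ylidene)undeca-5,9-dien-2-yl]oxy}cyclopent-2-en-1-one | O=C1CCC(OC(C(OC)OC)C(C/C=C(\C)CCC=C(C)C)=C(C)C)=C1
F6 | step 6 | 2-[(3E,5E)-3-(2,2-dimethoxyethylidene)-2,6,10-trimethylundeca-5,9-dien-2-yl]cyclopentane-1,3-dione | O=C1CCC(=O)C1C(C)(C)/C(C/C=C(\C)CCC=C(C)C)=C/C(OC)OC
F7 | step 8 | 2-[(3E,5E)-3-(2-hydroxyethylidene)-2,6,10-trimethylundeca-5,9-dien-2-yl]-2-(3-methylbut-2-en-1-yl)cyclopentane-1,3-dione | O=C1CCC(=O)C1(CC=C(C)C)C(C)(C)/C(C/C=C(\C)CCC=C(C)C)=C/CO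
F8 | step 8 | 2-[(3S,5E)-3-(2-hydroxyethyl)-2,6,10-trimethylundeca-5,9-dien-2-yl]-2-(3-methylbut-2-en-1-yl)cyclopentane-1,3-dione | CC(C)=CCC/C(C)=C/C[C@@H](CCO)C(C)(C)C1(CC=C(C)C)C(=O)CCC1=O
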